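**Assumptions.** The target is read from the SMILES as (2R,3R,4S,7R,9R,12S,14S,16S)-2,3-dihydroxytrinervita-1(15),8(19)-diene-9,14-diyl diacetate. Trinervitane (= cembrane) locants C-1 to C-20 are used for all intermediates. C-7 in 7 and 15–19 is an epimer mixture and C-1 in 18–20 is drawn as one epimer; both centres are reset or erased in step 11.

## Retrosynthetic overview

1. Target ⇐ one-pot double transannular cationic closure of macrocycle 19: epoxide-initiated C4–C16 bond, then C7–C16 bond from a latent 7,9-acetoxonium ion (cembrane → secotrinervitane → trinervitane).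
2. 14-Membered ring 18 ⇐ carbonyl-ene macrocyclisation, C-1 of the terminal isopropylidene onto the C-2 epoxy-aldehyde (the geranylgeranyl C14→C1 closure).
3. Acyclic chain 16 ⇐ Ni/Cr coupling (C8–C9) of bromoallyl alcohol 7 (from geraniol) with aldehyde 14 (from (S)-citronellal).
4. Ring order: 14-membered → six-membered → five-membered (leaving the 11-membered ring).

## Route

Step 1
Reactants: 1 geraniol
Product: 2 (2S,3S)-2,3-epoxygeraniol
Conditions: Ti(OiPr)4 (5 mol %), L-(+)-diethyl tartrate (7 mol %), t-BuOOH, 4 Å MS, CH2Cl2, −20 °C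
Reagents that add atoms: tert-butyl hydroperoxide, CC(C)(C)OO
Why: Sharpless asymmetric epoxidation of the allylic alcohol; L-(+)-tartrate gives the (2S,3S)-epoxide, which fixes C-3 and (after inversion in step 11) C-4 of the target.

Step 2
Reactants: 2 (2S,3S)-2,3-epoxygeraniol
Product: 4 3-[(2S,3S)-3-(hydroxymethyl)-2-methyloxiran-2-yl]propanal, via secondary ozonide 3 (not isolated)
Conditions: O3, CH2Cl2, −78 °C; then PPh3, −78 °C to rt
Reagents that add atoms: ozone, [O-][O+]=O
Why: Ozonolysis of the only remaining olefin gives the C-7 aldehyde; the epoxy alcohol is inert and no stereocentre is touched.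

Step 3
Reactants: 4 3-[(2S,3S)-3-(hydroxymethyl)-2-methyloxiran-2-yl]propanal; 5 vinyl bromide
Product: 7 (3RS)-2-bromo-5-[(2S,3S)-3-(hydroxymethyl)-2-methyloxiran-2-yl]pent-1-en-3-ol, via 1-bromovinyllithium 6 (not isolated)
Conditions: 5, LDA (2.2 equiv each), THF–Et2O–pentane, −110 °C; then 4, −110 to −78 °C; H2O
Reagents that add atoms: none
Why: 1,2-Addition of an α-bromoalkenyllithium (carbenoid kept at −110 °C) to the aldehyde installs C-8/C-19 as a 2-bromoallyl alcohol; the new C-7 carbinol is unselective, which does not matter because C-7 is re-set in step 11.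

Step 4
Reactants: 8 (S)-citronellal; 9 1-bromo-2-methylprop-1-ene
Product: 11 (4S,6S)-2,6,10-trimethylundeca-2,9-dien-4-ol, via isobutenylchromium dichloride 10 (not isolated)
Conditions: CrCl2 (3 equiv), NiCl2 (cat.), chiral oxazoline–sulfonamide ligand (enantiomer directing Re-face attack), Et3N, THF, rt
Reagents that add atoms: none
Why: Ligand-controlled asymmetric Nozaki–Hiyama–Kishi alkenylation; Re-face delivery of the isobutenyl group sets 14S, and 12S comes from the chiral pool.

Step 5
Reactants: 11 (4S,6S)-2,6,10-trimethylundeca-2,9-dien-4-ol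
Product: 12 (4S,6S)-2,6,10-trimethylundeca-2,9-dien-4-yl acetate
Conditions: Ac2O, pyridine, DMAP (cat.), CH2Cl2, 0 °C to rt
Reagents that add atoms: acetic anhydride, CC(=O)OC(C)=O
Why: Standard acylation installs the 14-acetate of the target and deactivates the adjacent olefin for step 6.

Step 6
Reactants: 12 (4S,6S)-2,6,10-trimethylundeca-2,9-dien-4-yl acetate
Product: 14 (4S,6S)-4,8-dimethyl-1-oxonon-7-en-6-yl acetate, via vicinal diol 13 (not isolated)
Conditions: OsO4 (2 mol %), NaIO4, 2,6-lutidine, dioxane–H2O, 0 °C to rt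
Reagents that add atoms: sodium periodate, [Na+].[O-]I(=O)(=O)=O (oxygen passed on through catalytic OsO4)
Why: Lemieux–Johnson cleavage is selective for the electron-rich remote trisubstituted olefin over the olefin deactivated by the allylic acetate (as in geranyl acetate), giving the C-9 aldehyde.

Step 7
Reactants: 7 (3RS)-2-bromo-5-[(2S,3S)-3-(hydroxymethyl)-2-methyloxiran-2-yl]pent-1-en-3-ol; 14 (4S,6S)-4,8-dimethyl-1-oxonon-7-en-6-yl acetate
Product: 16 (3S,4S,7RS,9R,12S,14S)-3,4-epoxy-2,7,9-trihydroxy-1,2-secocembra-1(15),8(19)-dien-14-yl acetate, via alkenylchromium dichloride 15 (not isolated)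
Conditions: CrCl2 (4 equiv), NiCl2 (cat.), chiral oxazoline–sulfonamide ligand (enantiomer directing Si-face attack), Et3N, THF, rt
Reagents that add atoms: none
Why: Asymmetric Nozaki–Hiyama–Kishi coupling of the 2-bromoalkene with the aldehyde forms C8–C9; ligand-controlled Si-face addition sets 9R, and free hydroxyls, epoxide and acetate are tolerated by Cr(II).

Step 8
Reactants: 16 (3S,4S,7RS,9R,12S,14S)-3,4-epoxy-2,7,9-trihydroxy-1,2-secocembra-1(15),8(19)-dien-14-yl acetate
Product: 17 (3R,4S,7RS,9R,12S,14S)-3,4-epoxy-7,9-dihydroxy-2-oxo-1,2-secocembra-1(15),8(19)-dien-14-yl acetate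
Conditions: TEMPO (10 mol %), PhI(OAc)2, CH2Cl2, 0 °C
Reagents that add atoms: none
Why: TEMPO/PhI(OAc)2 oxidises the primary epoxy alcohol to the epoxy aldehyde in preference to the two secondary alcohols (the C-3 descriptor changes by CIP priority only).

Step 9
Reactants: 17 (3R,4S,7RS,9R,12S,14S)-3,4-epoxy-7,9-dihydroxy-2-oxo-1,2-secocembra-1(15),8(19)-dien-14-yl acetate
Product: 18 (1R,2R,3S,4S,7RS,9R,12S,14S)-3,4-epoxy-2,7,9-trihydroxycembra-8(19),15-dien-14-yl acetate
Conditions: Me2AlCl (3.5 equiv), CH2Cl2 (1 mM), −78 °C, 1 h; cold aq. Rochelle salt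
Reagents that add atoms: none
Why: Proposed new method: the Al-chelated α,β-epoxy aldehyde (two equivalents of reagent are consumed as the 7,9-dialkoxide) is attacked by C-1 of the terminal isopropylidene with transfer of a methyl hydrogen, closing the 14-membered ring and unveiling the isopropenyl group, while the chelate between C=O and the oxirane oxygen exposes the face that gives the threo (2R) carbinol and the oxirane stays intact at −78 °C; closest known reaction type is the Lewis-acid-promoted type-I carbonyl-ene macrocyclisation of activated aldehydes onto isopropylidene termini.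

Step 10
Reactants: 18 (1R,2R,3S,4S,7RS,9R,12S,14S)-3,4-epoxy-2,7,9-trihydroxycembra-8(19),15-dien-14-yl acetate
Product: 19 7,9-O-(1-methoxyethylidene) derivative of 18 (cyclic methyl orthoacetate)
Conditions: MeC(OMe)3 (1.2 equiv), PPTS (cat.), CH2Cl2, 0 °C
Reagents that add atoms: trimethyl orthoacetate, COC(C)(OC)OC
Why: Acid-catalysed transorthoesterification closes the six-membered cyclic orthoester on the 2-methylene-1,3-diol in preference to the single hindered 2-OH, without breaking a C–O bond at C-7 or C-9.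

Step 11
Reactants: 19 7,9-O-(1-methoxyethylidene) derivative of 18 (cyclic methyl orthoacetate)
Product: 22 (2R,3R,4S,7R,9R,12S,14S,16S)-2,3-dihydroxytrinervita-1(15),8(19)-diene-9,14-diyl diacetate, via secotrinervitane dioxanylium triflate 20 (not isolated), via bis(trimethylsilyl) ether 21 (not isolated)
Conditions: TMSOTf (3.5 equiv), CH2Cl2 (2 mM), −78 to −40 °C; Et3N; then 1 M HCl, THF, 0 °C
Reagents that add atoms: trimethylsilyl trifluoromethanesulfonate, C[Si](C)(C)OS(=O)(=O)C(F)(F)F (its Me3Si groups end up in 20 and 21 only)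
Why: Proposed new method: TMSOTf silylates 2-OH, ionises the orthoester to a 2-methyl-1,3-dioxan-2-ylium ion and opens the oxirane at C-4, the isopropenyl CH2 (C-16) attacks C-4 anti to the leaving oxygen through a chair (C-4 inverted to S, 3-O equatorial), the TfOH released equilibrates the C-15 cation with its olefins, the 15(16)-olefin then alkylates the allylic acetoxonium at C-7 on the face syn to C-5 (cis-hydrindane, H-16 and H-7 cis) releasing the 9-acetate without ever breaking C9–O, and loss of H-1 gives the tetrasubstituted 1(15)-olefin; closest known reaction types are the epoxide-initiated cation–olefin (epoxy-ene) cyclisation and the opening of orthoester-derived acetoxonium ions by nucleophiles.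

## Compound list

1 | geraniol | CC(C)=CCC/C(C)=C/CO | starting material
2 | (2S,3S)-2,3-epoxygeraniol | CC(C)=CCC[C@]1(C)O[C@H]1CO | intermediate
3 | secondary ozonide of 2 (not isolated) | CC1(C)OOC(CC[C@]2(C)O[C@H]2CO)O1 | intermediate
4 | 3-[(2S,3S)-3-(hydroxymethyl)-2-methyloxiran-2-yl]propanal | O=CCC[C@]1(C)O[C@H]1CO | intermediate
5 | vinyl bromide | C=CBr | starting material
6 | 1-bromovinyllithium (not isolated) | [Li]C(Br)=C | intermediate
7 | (3RS)-2-bromo-5-[(2S,3S)-3-(hydroxymethyl)-2-methyloxiran-2-yl]pent-1-en-3-ol | C=C(Br)C(O)CC[C@]1(C)O[C@H]1CO | intermediate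
8 | (S)-citronellal | CC(C)=CCC[C@H](C)CC=O | starting material
9 | 1-bromo-2-methylprop-1-ene | CC(C)=CBr | starting material
10 | (2-methylprop-1-enyl)chromium(III) dichloride (not isolated) | CC(C)=C[Cr](Cl)Cl | intermediate
11 | (4S,6S)-2,6,10-trimethylundeca-2,9-dien-4-ol | CC(C)=CCC[C@H](C)C[C@H](O)C=C(C)C | intermediate
12 | (4S,6S)-2,6,10-trimethylundeca-2,9-dien-4-yl acetate | CC(C)=CCC[C@H](C)C[C@H](OC(C)=O)C=C(C)C | intermediate
13 | (4S,6S,9RS)-9,10-dihydroxy-2,6,10-trimethylundec-2-en-4-yl acetate (not isolated) | CC(C)(O)C(O)CC[C@H](C)C[C@H](OC(C)=O)C=C(C)C | intermediate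
14 | (4S,6S)-4,8-dimethyl-1-oxonon-7-en-6-yl acetate | O=CCC[C@H](C)C[C@H](OC(C)=O)C=C(C)C | intermediate
15 | alkenylchromium(III) dichloride from 7, CrCl2 in place of Br (not isolated) | C=C([Cr](Cl)Cl)C(O)CC[C@]1(C)O[C@H]1CO | intermediate
16 | (3S,4S,7RS,9R,12S,14S)-3,4-epoxy-2,7,9-trihydroxy-1,2-secocembra-1(15),8(19)-dien-14-yl acetate | C=C([C@H](O)CC[C@H](C)C[C@H](OC(C)=O)C=C(C)C)C(O)CC[C@]1(C)O[C@H]1CO | intermediate
17 | (3R,4S,7RS,9R,12S,14S)-3,4-epoxy-7,9-dihydroxy-2-oxo-1,2-secocembra-1(15),8(19)-dien-14-yl acetate | C=C([C@H](O)CC[C@H](C)C[C@H](OC(C)=O)C=C(C)C)C(O)CC[C@]1(C)O[C@H]1C=O | intermediate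
18 | (1R,2R,3S,4S,7RS,9R,12S,14S)-3,4-epoxy-2,7,9-trihydroxycembra-8(19),15-dien-14-yl acetate | C=C1[C@H](O)CC[C@H](C)C[C@H](OC(C)=O)[C@H](C(C)=C)[C@@H](O)[C@@H]2O[C@@]2(C)CCC1O | intermediate
19 | 7,9-O-(1-methoxyethylidene) derivative of 18 (cyclic methyl orthoacetate, 2-OH free) | C=C1[C@H]3CC[C@H](C)C[C@H](OC(C)=O)[C@H](C(C)=C)[C@@H](O)[C@@H]2O[C@@]2(C)CCC1OC(C)(OC)O3 | intermediate
20 | 14-acetoxy-2,3-bis(trimethylsilyloxy)-7,16-secotrinervita-8(19),15-diene with O-7/O-9 bridged as a 2-methyl-1,3-dioxan-2-ylium triflate (not isolated) | C=C1[C@H]3CC[C@H](C)C[C@H](OC(C)=O)[C@@H]2C(C)=C[C@](C)(CCC1OC(C)=[O+]3)[C@@H](O[Si](C)(C)C)[C@@H]2O[Si](C)(C)C.[O-]S(=O)(=O)C(F)(F)F | intermediate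
21 | 2,3-bis-O-(trimethylsilyl) ether of 22 (not isolated) | C=C1[C@H](OC(C)=O)CC[C@H](C)C[C@H](OC(C)=O)C2=C(C)[C@@H]3[C@H]1CC[C@]3(C)[C@@H](O[Si](C)(C)C)[C@@H]2O[Si](C)(C)C | intermediate
22 | (2R,3R,4S,7R,9R,12S,14S,16S)-2,3-dihydroxytrinervita-1(15),8(19)-diene-9,14-diyl diacetate (CNP0286573.1) | C=C1[C@H](OC(C)=O)CC[C@H](C)C[C@H](OC(C)=O)C2=C(C)[C@@H]3[C@H]1CC[C@]3(C)[C@@H](O)[C@@H]2O | target

## Step count and risks

Total step count: 11. Longest linear sequence: 8 steps (1, 2, 3, 7, 8, 9, 10, 11 from geraniol; equally 4–11 from (S)-citronellal).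

The three steps most likely to fail:

**Step 11.** The second closure needs the 15(16)-olefin, which must be reached by acid equilibration of the kinetic olefins. The final proton loss must choose H-1 over H-16 and H-17. The allylic 14-acetate and the 9-acetate must survive TfOH at low temperature. The fallback sets out from 19 and comes back at 21, separating the two closures and making the first one a radical process. Cp2TiCl (Cp2TiCl2/Mn, THF, rt, bicarbonate work-up) opens the oxirane homolytically at C-4; the β-titanoxy radical closes 6-endo onto the isopropenyl group and ends by Ti-mediated β-hydride loss. This gives the defined exocyclic olefin 14-acetoxy-7,9-O-(1-methoxyethylidene)-7,16-secotrinervita-8(19),15(17)-diene-2,3-diol F1, with the orthoester untouched. F1 is then treated with TMSOTf alone, where only the olefin shift and the acetoxonium alkylation remain, giving 21 and, after the acidic work-up, 22.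

**Step 9.** The ene donor is deactivated by the allylic acetate, the ring is 14-membered, and the 2R (threo) outcome depends on chelation. The fallback sets out from 17 and comes back at 18, replacing the Lewis-acid ene reaction by a neutral allylmetal addition. Ene-type allylic chlorination of the isobutenyl group (NCS, cat. PhSeCl, CH2Cl2) gives the transposed allylic chloride (1RS,3R,4S,7RS,9R,12S,14S)-1-chloro-3,4-epoxy-7,9-dihydroxy-2-oxo-1,2-secocembra-8(19),15-dien-14-yl acetate F2. CrCl2 in THF/DMF at high dilution (intramolecular Nozaki–Hiyama allylation) then forms the same C1–C2 bond through the γ-carbon of the allylchromium, giving 18.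

**Step 7.** A hindered 2-bromoalkene carrying free hydroxyls is coupled under ligand control, and 9R rests entirely on the catalyst. The fallback sets out from 14 (with 6 and 4) and comes back at 16; C-9 is set by a ketone reduction instead. Reagent 6 is added to 14 at −110 °C to give (4S,6S,9RS)-10-bromo-9-hydroxy-2,6-dimethylundeca-2,10-dien-4-yl acetate F3. Dess–Martin oxidation gives the α-bromo enone (4S,6S)-10-bromo-2,6-dimethyl-9-oxoundeca-2,10-dien-4-yl acetate F4. Reduction with (S)-Me-CBS/catecholborane (bromovinyl as the large group) gives (4S,6S,9R)-10-bromo-9-hydroxy-2,6-dimethylundeca-2,10-dien-4-yl acetate F5. F5 is then joined to aldehyde 4 by an ordinary achiral CrCl2/NiCl2 coupling to give 16 (7RS).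

## Further compounds

F1 | step 11 | 14-acetoxy-7,9-O-(1-methoxyethylidene)-7,16-secotrinervita-8(19),15(17)-diene-2,3-diol | C=C1[C@H]3CC[C@H](C)C[C@H](OC(C)=O)[C@@H]2C(=C)C[C@](C)(CCC1OC(C)(OC)O3)[C@@H](O)[C@@H]2O
F2 | step 9 | (1RS,3R,4S,7RS,9R,12S,14S)-1-chloro-3,4-epoxy-7,9-dihydroxy-2-oxo-1,2-secocembra-8(19),15-dien-14-yl acetate | C=C([C@H](O)CC[C@H](C)C[C@H](OC(C)=O)C(Cl)C(C)=C)C(O)CC[C@]1(C)O[C@H]1C=O
F3 | step 7 | (4S,6S,9RS)-10-bromo-9-hydroxy-2,6-dimethylundeca-2,10-dien-4-yl acetate | C=C(Br)C(O)CC[C@H](C)C[C@H](OC(C)=O)C=C(C)C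
F4 | step 7 | (4S,6S)-10-bromo-2,6-dimethyl-9-oxoundeca-2,10-dien-4-yl acetate | C=C(Br)C(=O)CC[C@H](C)C[C@H](OC(C)=O)C=C(C)C
F5 | step 7 | (4S,6S,9R)-10-bromo-9-hydroxy-2,6-dimethylundeca-2,10-dien-4-yl acetate | C=C(Br)[C@H](O)CC[C@H](C)C[C@H](OC(C)=O)C=C(C)C
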